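## Analysis of the target

Target 15 is a 2,4-disubstituted furan (numbered O1, C2 to C5). C2 carries a 2,5-dihydroxyphenyl ring, a hydroquinone joined through the carbon ortho to one hydroxyl; C4 carries an acyclic chain C1'–C4' with two methyls on C4'; C3 and C5 are CH. C1' is the only stereocentre, a furylic secondary carbinol carbon esterified as the 3-methylbutanoate, with the (R) configuration. There is therefore no relative stereochemistry to control, but also no neighbouring centre to relay from. C2' is a methylene and C3'=C4' a trisubstituted alkene, so C1' bears a linear prenyl group. The sensitive functions are: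

- the free hydroquinone, which air oxidises to the quinone, fastest as the phenoxide;
- the electron-rich furan, which is attacked by acid, electrophiles and oxidants;
- the furylic ester, which can ionise to a furan-stabilised cation (racemising C1') and is cleaved by base;
- the prenyl alkene.

Three things make the synthesis hard: carbon substitution at a furan β-position, where metalation and electrophilic chemistry prefer α; an enantioenriched furylic carbinol; and the linear prenyl group beside it, since a prenyl metal adds to a furan-4-carbaldehyde normally at its substituted terminus and gives the branched 1,1-dimethylallyl isomer. The strategy rests on one feature: C1' lies between furan C4 and C2', and C2' is bonded to the alkenyl carbon C3'. C1'–C2' can thus be the two carbons of a vinyl group on boron, with the furan delivered to the internal carbon, the 2-methylpropenyl group to the terminal carbon, and boron left on C1' as the placeholder for oxygen.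

## Retrosynthetic reasoning

**15 ⇒ 14.** The two phenolic O–H bonds are traced back to O–Si bonds. The hydroquinone is the most oxidation-prone part of the molecule and its acidic protons would quench every organometallic used earlier, so it stays masked until the last operation. Triisopropylsilyl ethers are chosen because they survive an alkyllithium at low temperature, palladium catalysis, mild aqueous base and acylation, and fall to buffered fluoride. The forward reaction must cleave two aryl silyl ethers without touching the furylic ester.

**14 ⇒ 12 + 13.** The ester is cut at the acyl C–O bond. The C1'–O bond is not involved, so acylation of 12 with 13 cannot affect the configuration. The ester must come late because it would not survive the organolithium needed earlier.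

**12 ⇒ 11.** The C1'–O bond is traced back to a C1'–B bond. Oxidation of a secondary boronic ester proceeds with retention, so an enantioenriched boronic ester 11 is a full equivalent of the carbinol. Boron is also exactly what the key bond-forming event leaves on C1'.

**11 ⇒ 5 + 8 + 7 (through 9 and 10).** Two bonds are cut at once: furan C4–C1' and C2'–C3'. They flank the two-carbon unit C1'–C2', which becomes the vinyl group of 8. Cutting C1'–C2' instead would lead back to an aldehyde plus a prenyl nucleophile and the branched-isomer problem. Cutting only C4–C1' would demand a separately made chiral electrophile. The double cut gives three simple pieces, creates the stereocentre in the same event as both C–C bonds, and fixes the linear prenyl connectivity by mechanism. The forward reaction has to do three things: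

- generate the β-lithiofuran 9 from bromide 5 without letting it isomerise;
- capture it on boron as the ate complex 10;
- induce, with a chiral palladium catalyst and triflate 7, an enantioselective shift of the furyl group from boron to carbon that outruns direct cross-coupling.

**7 ⇒ 6.** The enol triflate is cut at the O–S bond and comes from the aldehyde 6 by O-sulfonylation and loss of the α-proton. The two methyls on the β-carbon are identical, so no alkene geometry has to be controlled.

**5 ⇒ 3 + 4.** The only bond joining the two rings, furan C2–aryl C1, is cut. In 4 the C2–Br bond α to oxygen is the more reactive toward palladium, so a cross-coupling with boronate 3 should install the aryl group there and leave the C4 bromide as the handle for the key step. This puts the β-substituent in place without any β-selective furan functionalisation.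

**3 ⇒ 2 ⇒ 1.** The aryl C–B bond is traced to the C–Br bond of 2 by palladium-catalysed borylation, which avoids an ortho-silyloxy aryllithium and its silyl migration. The O–Si bonds of 2 go back to commercial 1. The hydroquinone ring is bought, not built.

## Alternatives that were turned down

**Alternative 1: benzannulation to build the hydroquinone ring.**
- Disconnection: the arene is taken apart into the terminal alkyne of ethynylfuran A2, the vinyl(methoxy)carbene unit of the chromium complex A3, (CO)5Cr=C(OMe)CH=CH2, and one carbonyl ligand.
- Forward key step: warming A2 with A3 (Dötz benzannulation). Alkyne insertion into the Cr=C bond, CO insertion to a vinylketene, 6π-electrocyclisation and tautomerisation should give, after oxidative removal of chromium, the 4-methoxyphenol A1, with the furyl-bearing carbon next to the new hydroxyl.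
- For: three C–C bonds and the whole oxygenation pattern arise in one operation, the regiochemistry with a terminal alkyne is predictable, and an ester is tolerated.
- Against:
  - The ring being built is the one part of the target that is commercially available with the right substituents.
  - The reaction needs stoichiometric zerovalent chromium, and A3 is an unhindered vinyl carbene complex prone to polymerisation.
  - A1 still carries a methyl ether. Lewis-acid demethylation would ionise the furylic ester. Oxidative demethylation through the quinone with (NH4)2Ce(NO3)6 threatens the furan and the prenyl alkene.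
  - A2 already contains C1', the prenyl chain and the ester, so the real problem is untouched and merely moved to an earlier stage on a more fragile 2-ethynylfuran.
- Comparison: it is stronger on one point, since it differentiates the two phenolic oxygens, which would matter for selectively derivatised analogues. The target does not need that. The chosen route takes the arene from 1 and spends its key step on the stereocentre and the two bonds around it.

**Alternative 2: ring-closing metathesis to form the furan.**
- Disconnection: furan C3=C4, leading back to the acyclic mixed acetal A5, in which an aryl vinyl carbinol and ethanol are bound to the aldehyde carbon of a 2-substituted acrolein that already carries C1' with its ester.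
- Forward key step: second-generation Grubbs catalyst should close the 5-ethoxy-2,5-dihydrofuran between the vinyl group and the 1,1-disubstituted alkene. Pyridinium p-toluenesulfonate in the same pot should then expel ethanol to give the bis-silyl ether A4.
- For: the furan substitution pattern is fixed by the acyclic precursor, so no site selectivity on a dihalofuran and no lithiofuran are involved. A4 is one desilylation from the target. On end-game length it is stronger than the chosen route, which needs three steps after its key step.
- Against:
  - C1' has to be set by a separate asymmetric step on an allylic carbinol next to a 1,1-disubstituted alkene, and the key step does nothing for it.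
  - The acetal C–O bond to the benzylic and allylic carbon of A5 ionises easily, and the mixed acetal must be assembled from two different partners.
  - Metathesis onto a 1,1-disubstituted alkene flanked by the acyloxy-bearing carbon is slow, and the prenyl alkene is a third olefin the ruthenium carbene can engage.
  - The acid used for aromatisation meets an allylic ester that is becoming a furylic one.
  - Building A5 needs more steps than the whole chosen route.
- Comparison: the chosen route offers, in place of the short end game, a key step that solves the stereocentre and the linear prenyl unit together from three simple pieces.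

**Alternative 3: gold-catalysed cycloisomerisation of an epoxy alkynol.**
- Disconnection: the furan O1–C2 bond and the aromatisation, leading back to the alkynyl epoxy alcohol A7, whose epoxide comes from a Sharpless asymmetric epoxidation of a 2-alkynyl allylic alcohol.
- Forward key step: Ph3PAuNTf2 (monovalent gold) activates the aryl alkyne of A7 and the primary hydroxyl adds 5-endo-dig. The enol ether so formed opens the epoxide at the quaternary carbon, and loss of a proton should give the furan carbinol A6 (identical with 12), with the carbinol C–O bond never broken.
- For: the configuration at C1' would come from the Sharpless epoxidation, which is more predictable than an enantioselective metallate shift with a little-tested heteroaryl migrating group. On that point it is stronger. The furan forms under nearly neutral conditions, and the end game from A6 is the same as from 12.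
- Against:
  - A7 requires an enyne allylic alcohol of defined geometry that contains the skipped prenyl alkene and the aryl alkyne, so several C–C bond-forming steps precede the epoxidation.
  - The epoxide of A7 is tertiary and propargylic, so the Lewis-acidic gold can ionise it before the hydroxyl has cyclised.
  - The ortho-silyloxy aryl alkyne offers the aryl oxygen as a competing nucleophile toward the activated alkyne.
  - Reaching A6 would take roughly twice as many steps as reaching 12 by the chosen route.
- Comparison: the chosen strategy gives up some predictability in the enantioselection and gains a five-step access to the same carbinol in which stereocentre, β-furyl bond and linear prenyl bond arise together.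

Key step: step 5

Assumption: both antipodes of the Mandyphos-type ligand 1,1′-bis[bis(4-methoxy-3,5-dimethylphenyl)phosphino]-2,2′-bis[α-(dimethylamino)benzyl]ferrocene are available, and the antipode is used that directs the furyl shift to the face of the vinyl group that gives (R)-11.

## Route

Step 1
Reactants: 1 2-bromobenzene-1,4-diol (bromohydroquinone)
Product: 2 2-bromo-1,4-bis(triisopropylsilyloxy)benzene
Conditions: TIPSCl, imidazole, DMF, rt to 40 °C, argon
Reagents that add atoms: chlorotriisopropylsilane, CC(C)[Si](Cl)(C(C)C)C(C)C
Why: Imidazole-promoted O-silylation of phenols; both hydroxyls are unhindered enough for the bulky silyl chloride with gentle warming, and exclusion of air prevents quinone formation before protection is complete.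

Step 2
Reactants: 2 2-bromo-1,4-bis(triisopropylsilyloxy)benzene
Product: 3 2-[2,5-bis(triisopropylsilyloxy)phenyl]-4,4,5,5-tetramethyl-1,3,2-dioxaborolane
Conditions: bis(pinacolato)diboron, PdCl2(dppf) (dppf = 1,1′-bis(diphenylphosphino)ferrocene), KOAc, 1,4-dioxane, 90 °C
Reagents that add atoms: bis(pinacolato)diboron, CC1(C)OB(OC1(C)C)B1OC(C)(C)C(C)(C)O1
Why: Miyaura borylation; the weak acetate base activates the diboron through an acetato-palladium intermediate without cleaving aryl silyl ethers or promoting biaryl formation, and no aryllithium is generated next to a silyloxy group.

Step 3
Reactants: 3 2-[2,5-bis(triisopropylsilyloxy)phenyl]-4,4,5,5-tetramethyl-1,3,2-dioxaborolane, 4 2,4-dibromofuran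
Product: 5 4-bromo-2-[2,5-bis(triisopropylsilyloxy)phenyl]furan
Conditions: Pd(PPh3)4, aq. Na2CO3, DME, 70 °C; 4 in slight excess
Reagents that add atoms: none
Why: Suzuki–Miyaura coupling; oxidative addition of zerovalent palladium is faster at the C2–Br bond α to the ring oxygen than at the β C4–Br bond, so the aryl group should enter at C2 and the β-bromide is kept, and carbonate at moderate temperature should leave the bulky aryl silyl ethers intact.

Step 4
Reactants: 6 isobutyraldehyde (2-methylpropanal)
Product: 7 2-methylprop-1-en-1-yl trifluoromethanesulfonate
Conditions: Tf2O, 2,6-di-tert-butyl-4-methylpyridine, CH2Cl2, 0 °C to rt; distillation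
Reagents that add atoms: trifluoromethanesulfonic anhydride, O=S(=O)(OS(=O)(=O)C(F)(F)F)C(F)(F)F
Why: Enol triflate formation from an enolisable aldehyde; O-sulfonylation of the carbonyl and removal of the single α-proton by the hindered non-nucleophilic pyridine gives the vinyl triflate, and the two identical β-methyls mean there is only one alkene isomer.

Step 5
Reactants: 5 4-bromo-2-[2,5-bis(triisopropylsilyloxy)phenyl]furan, 8 vinylboronic acid pinacol ester (4,4,5,5-tetramethyl-2-vinyl-1,3,2-dioxaborolane), 7 2-methylprop-1-en-1-yl trifluoromethanesulfonate
Product: 11 2-{(1R)-1-[5-(2,5-bis(triisopropylsilyloxy)phenyl)furan-3-yl]-4-methylpent-3-en-1-yl}-4,4,5,5-tetramethyl-1,3,2-dioxaborolane, via 4-lithiofuran 9 (not isolated), via lithium furyl(vinyl)boronate complex 10 (not isolated)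
Conditions: t-BuLi (2 equiv), Et2O, −78 °C; 8, −78 °C to rt; solvent exchange to THF; 7, Pd(OAc)2 (2 mol%), 1,1′-bis[bis(4-methoxy-3,5-dimethylphenyl)phosphino]-2,2′-bis[α-(dimethylamino)benzyl]ferrocene (antipode giving (R)-11, 2.4 mol%), KOTf, THF, 60 °C
Reagents that add atoms: none
Why: Bromine–lithium exchange with two equivalents of t-BuLi at −78 °C gives the 4-lithiofuran 9, which is trapped on the empty boron orbital of 8 as the four-coordinate boronate 10 before it can equilibrate to the more stable 5-lithio isomer. Zerovalent palladium formed from Pd(OAc)2 and the bisphosphine adds oxidatively to the C–O bond of 7, and since triflate does not coordinate, the cationic alkenyl divalent palladium species binds the vinyl group of 10. This triggers a 1,2-metallate shift in which the furyl group moves from boron to the boron-bearing internal carbon on the face opposite palladium while palladium takes the terminal carbon, and C(sp3)–C(sp2) reductive elimination then forms the CH2–CH= bond and regenerates zerovalent palladium. The closest known reaction type is the palladium-catalysed enantioselective conjunctive cross-coupling of vinylboron ate complexes with alkenyl triflates, and no ring is closed. The new stereocentre C1' is set by catalyst control alone, because the chiral pocket of the ferrocenyl bisphosphine decides which face of the bound vinyl group meets the migrating furyl carbon. Regiochemistry is secured by the mechanism, since the alkenyl group can only be delivered to the carbon that carries palladium, so the prenyl unit must be linear. The step further needs the metallate shift to outrun direct transmetalation and β-hydride elimination, which the wide-bite-angle ligand and a halide-free cationic palladium centre favour, and KOTf is added to remove the LiBr from the exchange as KBr for that reason. The aryl silyl ethers and the furan C5–H are not expected to react under these conditions.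

Step 6
Reactants: 11 2-{(1R)-1-[5-(2,5-bis(triisopropylsilyloxy)phenyl)furan-3-yl]-4-methylpent-3-en-1-yl}-4,4,5,5-tetramethyl-1,3,2-dioxaborolane
Product: 12 (1R)-1-{5-[2,5-bis(triisopropylsilyloxy)phenyl]furan-3-yl}-4-methylpent-3-en-1-ol
Conditions: NaBO3·4H2O, THF/H2O (1:1), rt
Reagents that add atoms: sodium perborate NaBO3 (supplies the hydroxyl oxygen), [Na+].[O-]OB=O
Why: Oxidation of a secondary boronic ester; the peroxide adds to boron and C1' migrates from boron to oxygen with retention, so (R)-11 should give (R)-12, and perborate is mild enough to spare the aryl silyl ethers, the furan and the alkene.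

Step 7
Reactants: 12 (1R)-1-{5-[2,5-bis(triisopropylsilyloxy)phenyl]furan-3-yl}-4-methylpent-3-en-1-ol, 13 3-methylbutanoyl chloride (isovaleryl chloride)
Product: 14 (1R)-1-{5-[2,5-bis(triisopropylsilyloxy)phenyl]furan-3-yl}-4-methylpent-3-en-1-yl 3-methylbutanoate
Conditions: Et3N, DMAP (cat.), CH2Cl2, 0 °C to rt
Reagents that add atoms: none
Why: DMAP-catalysed acylation of a secondary alcohol by an acid chloride; the C1'–O bond is not broken, and the basic medium avoids ionisation of the furylic carbinol, so the configuration should be unchanged.

Step 8
Reactants: 14 (1R)-1-{5-[2,5-bis(triisopropylsilyloxy)phenyl]furan-3-yl}-4-methylpent-3-en-1-yl 3-methylbutanoate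
Product: 15 (1R)-1-[5-(2,5-dihydroxyphenyl)furan-3-yl]-4-methylpent-3-en-1-yl 3-methylbutanoate
Conditions: Bu4NF, AcOH, THF, 0 °C, degassed, argon
Reagents that add atoms: none
Why: Fluoride-induced cleavage of aryl silyl ethers; phenoxide is a good leaving group from silicon so the reaction should be fast at 0 °C, and the acetic acid buffer protonates each phenoxide as it forms, which protects the ester from base and the hydroquinone from aerobic oxidation.

## Compound list

1 | 2-bromobenzene-1,4-diol (bromohydroquinone) | Oc1ccc(O)c(Br)c1 | starting material
2 | 2-bromo-1,4-bis(triisopropylsilyloxy)benzene | Brc1cc(O[Si](C(C)C)(C(C)C)C(C)C)ccc1O[Si](C(C)C)(C(C)C)C(C)C | intermediate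
3 | 2-[2,5-bis(triisopropylsilyloxy)phenyl]-4,4,5,5-tetramethyl-1,3,2-dioxaborolane | CC1(C)OB(c2cc(O[Si](C(C)C)(C(C)C)C(C)C)ccc2O[Si](C(C)C)(C(C)C)C(C)C)OC1(C)C | intermediate
4 | 2,4-dibromofuran | Brc1coc(Br)c1 | starting material
5 | 4-bromo-2-[2,5-bis(triisopropylsilyloxy)phenyl]furan | Brc1coc(-c2cc(O[Si](C(C)C)(C(C)C)C(C)C)ccc2O[Si](C(C)C)(C(C)C)C(C)C)c1 | intermediate
6 | isobutyraldehyde (2-methylpropanal) | CC(C)C=O | starting material
7 | 2-methylprop-1-en-1-yl trifluoromethanesulfonate | CC(C)=COS(=O)(=O)C(F)(F)F | intermediate
8 | vinylboronic acid pinacol ester (4,4,5,5-tetramethyl-2-vinyl-1,3,2-dioxaborolane) | C=CB1OC(C)(C)C(C)(C)O1 | starting material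
9 | 4-lithio-2-[2,5-bis(triisopropylsilyloxy)phenyl]furan | [Li]c1coc(-c2cc(O[Si](C(C)C)(C(C)C)C(C)C)ccc2O[Si](C(C)C)(C(C)C)C(C)C)c1 | intermediate (not isolated)
10 | lithium {5-[2,5-bis(triisopropylsilyloxy)phenyl]furan-3-yl}(vinyl)(pinacolato)borate | [Li+].C=C[B-]1(OC(C)(C)C(C)(C)O1)c1coc(-c2cc(O[Si](C(C)C)(C(C)C)C(C)C)ccc2O[Si](C(C)C)(C(C)C)C(C)C)c1 | intermediate (not isolated)
11 | 2-{(1R)-1-[5-(2,5-bis(triisopropylsilyloxy)phenyl)furan-3-yl]-4-methylpent-3-en-1-yl}-4,4,5,5-tetramethyl-1,3,2-dioxaborolane | CC(C)=CC[C@@H](B1OC(C)(C)C(C)(C)O1)c1coc(-c2cc(O[Si](C(C)C)(C(C)C)C(C)C)ccc2O[Si](C(C)C)(C(C)C)C(C)C)c1 | intermediate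
12 | (1R)-1-{5-[2,5-bis(triisopropylsilyloxy)phenyl]furan-3-yl}-4-methylpent-3-en-1-ol | CC(C)=CC[C@@H](O)c1coc(-c2cc(O[Si](C(C)C)(C(C)C)C(C)C)ccc2O[Si](C(C)C)(C(C)C)C(C)C)c1 | intermediate
13 | 3-methylbutanoyl chloride (isovaleryl chloride) | CC(C)CC(Cl)=O | starting material
14 | (1R)-1-{5-[2,5-bis(triisopropylsilyloxy)phenyl]furan-3-yl}-4-methylpent-3-en-1-yl 3-methylbutanoate | CC(C)=CC[C@@H](OC(=O)CC(C)C)c1coc(-c2cc(O[Si](C(C)C)(C(C)C)C(C)C)ccc2O[Si](C(C)C)(C(C)C)C(C)C)c1 | intermediate
15 | (1R)-1-[5-(2,5-dihydroxyphenyl)furan-3-yl]-4-methylpent-3-en-1-yl 3-methylbutanoate | CC(C)=CC[C@@H](OC(=O)CC(C)C)c1coc(-c2cc(O)ccc2O)c1 | target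

## Step count and risk

Total step count: 8. Longest linear sequence: 7 steps (steps 1, 2, 3, 5, 6, 7, 8); step 4 is a one-step side branch that joins at step 5.

Least certain steps:

**Step 5 (key step).** Several processes can go wrong:
- isomerisation of the β-lithiofuran to the α-lithio species if the temperature rises before boron capture;
- inhibition of the cationic palladium centre by residual bromide;
- direct transfer of furyl or vinyl from boron to palladium, giving simple cross-coupling instead of the metallate shift;
- β-hydride elimination from the alkylpalladium intermediate;
- poor facial selectivity, because a furan-3-yl migrating group is smaller and more electron-rich than the aryl groups for which the ligand is best established.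

Fallback, from 5 back to 12: bromide 5 would be lithiated as before and the lithiofuran added to the Weinreb amide N-methoxy-N,4-dimethylpent-3-enamide F1, made in one step from commercial 4-methylpent-3-enoic acid. This would give the ketone 1-{5-[2,5-bis(triisopropylsilyloxy)phenyl]furan-3-yl}-4-methylpent-3-en-1-one F2. Corey–Bakshi–Shibata reduction of F2 with the (S)-2-methyl oxazaborolidine and catecholborane at low temperature (furyl as the large group, by analogy with aryl alkyl ketones) should give carbinol 12. Catecholborane is chosen so that the prenyl alkene is not hydroborated. The route is rejoined at 12.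

**Step 3.** The likely failures are loss of site selectivity (a second coupling at C4 once the first aryl group is on), protodeboronation of the hindered, electron-rich boronate, and partial cleavage of the aryl silyl ethers by aqueous base.

Fallback, from 4 and 2 back to 5, bypassing 3: the polarity would be reversed. Selective bromine–lithium exchange at the α-position of 4 with n-BuLi at −78 °C would give 4-bromo-2-lithiofuran F3. Transmetalation with ZnCl2 would give (4-bromofuran-2-yl)zinc chloride F4. Negishi coupling of F4 with aryl bromide 2 under anhydrous, base-free conditions (Pd(OAc)2 with 2-dicyclohexylphosphino-2′,6′-dimethoxybiphenyl) would lead to 5.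

**Step 4.** The likely failures are acid-promoted self-condensation of the aldehyde in competition with O-sulfonylation, and loss of the low-boiling triflate on isolation.

Fallback, from 6 back to 7: 6 would be converted with TMSCl and Et3N in DMF into trimethyl[(2-methylprop-1-en-1-yl)oxy]silane F5. Cleavage with MeLi would give the regiodefined lithium 2-methylprop-1-en-1-olate F6, which would be O-sulfonylated with N-phenylbis(trifluoromethanesulfonimide) to give 7.

**Step 8.** The likely failures are air oxidation of the liberated hydroquinone to the quinone while phenoxide is present, and fluoride- or phenoxide-induced loss of the ester.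

Fallback, from 14 back to 15: the oxidation would be accepted and used. After buffered desilylation of 14, the crude material would be oxidised completely with Ag2O to the quinone (1R)-1-[5-(3,6-dioxocyclohexa-1,4-dien-1-yl)furan-3-yl]-4-methylpent-3-en-1-yl 3-methylbutanoate F7. F7 can be purified without special precautions and would be reduced in a two-phase system with aqueous Na2S2O4 immediately before isolation of 15.

## Further compounds

F1 | step 5 | N-methoxy-N,4-dimethylpent-3-enamide | CC(C)=CCC(=O)N(C)OC
F2 | step 5 | 1-{5-[2,5-bis(triisopropylsilyloxy)phenyl]furan-3-yl}-4-methylpent-3-en-1-one | CC(C)=CCC(=O)c1coc(-c2cc(O[Si](C(C)C)(C(C)C)C(C)C)ccc2O[Si](C(C)C)(C(C)C)C(C)C)c1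
F3 | step 3 | 4-bromo-2-lithiofuran | [Li]c1cc(Br)co1
F4 | step 3 | (4-bromofuran-2-yl)zinc chloride | Cl[Zn]c1cc(Br)co1
F5 | step 4 | trimethyl[(2-methylprop-1-en-1-yl)oxy]silane | CC(C)=CO[Si](C)(C)C
F6 | step 4 | lithium 2-methylprop-1-en-1-olate | CC(C)=CO[Li]
F7 | step 8 | (1R)-1-[5-(3,6-dioxocyclohexa-1,4-dien-1-yl)furan-3-yl]-4-methylpent-3-en-1-yl 3-methylbutanoate | CC(C)=CC[C@@H](OC(=O)CC(C)C)c1coc(C2=CC(=O)C=CC2=O)c1
A1 | alternative 1 | (1R)-1-[5-(2-hydroxy-5-methoxyphenyl)furan-3-yl]-4-methylpent-3-en-1-yl 3-methylbutanoate | CC(C)=CC[C@@H](OC(=O)CC(C)C)c1coc(-c2cc(OC)ccc2O)c1
A2 | alternative 1 | (1R)-1-(5-ethynylfuran-3-yl)-4-methylpent-3-en-1-yl 3-methylbutanoate | CC(C)=CC[C@@H](OC(=O)CC(C)C)c1coc(C#C)c1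
A3 | alternative 1 | pentacarbonyl[methoxy(vinyl)carbene]chromium, (CO)5Cr=C(OMe)CH=CH2 | COC(C=C)=[Cr](=C=O)(=C=O)(=C=O)(=C=O)=C=O
A4 | alternative 2 | (1R)-1-{5-[2,5-bis(tert-butyldimethylsilyloxy)phenyl]furan-3-yl}-4-methylpent-3-en-1-yl 3-methylbutanoate | CC(C)=CC[C@@H](OC(=O)CC(C)C)c1coc(-c2cc(O[Si](C)(C)C(C)(C)C)ccc2O[Si](C)(C)C(C)(C)C)c1
A5 | alternative 2 | (3R)-2-{ethoxy[1-(2,5-bis(tert-butyldimethylsilyloxy)phenyl)prop-2-en-1-yloxy]methyl}-6-methylhepta-1,5-dien-3-yl 3-methylbutanoate (acetal and benzylic carbons as mixtures) | CC(C)=CC[C@@H](OC(=O)CC(C)C)C(=C)C(OCC)OC(C=C)c1cc(O[Si](C)(C)C(C)(C)C)ccc1O[Si](C)(C)C(C)(C)C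
A6 | alternative 3 | (1R)-1-{5-[2,5-bis(triisopropylsilyloxy)phenyl]furan-3-yl}-4-methylpent-3-en-1-ol (identical with 12) | CC(C)=CC[C@@H](O)c1coc(-c2cc(O[Si](C(C)C)(C(C)C)C(C)C)ccc2O[Si](C(C)C)(C(C)C)C(C)C)c1
A7 | alternative 3 | [(2S,3R)-2-{[2,5-bis(triisopropylsilyloxy)phenyl]ethynyl}-3-(3-methylbut-2-en-1-yl)oxiran-2-yl]methanol | CC(C)=CC[C@H]1O[C@]1(CO)C#Cc1cc(O[Si](C(C)C)(C(C)C)C(C)C)ccc1O[Si](C(C)C)(C(C)C)C(C)C
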